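The ratio I wanted for this flask was that of saturated [X] to the [L] charged. It has 0.050 M of L and 1.30 equiv of J, and it stops at 2.0 min.

| flask | L | J | remark | time | volume of the second phase over the first |
|---|---|---|---|---|---|
| spring | 0.075 M | 1.3 equiv | run made earlier |  |  |
| flask | 0.050 M | 1.30 equiv |  | 2.0 min | 1.0 |

- spring (time / s: X / %, Z / %): 10.0: 25, 16; 15.0: 36, 26; 20.0: 47, 35; 25.0: 52, 45

(each reading ± 1.5 percentage points)

- what is said of X includes Z
- in the second phase: J; everything else is in the first
- charges count per volume of the first phase; a concentration in a rate is the amount of a species over the volume of its own phase; every rate counts per litre of the first phase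
- Z is a solid; its amount is given per volume of the solution
- steps that have been proposed: Q <-> J; L + Q -> X; Q + X -> E; Z <-> X; X <-> G; Q -> D
- the earlier runs hold the two phases in the same ratio of volumes as the flask asked about

1. the X and Z together standing at 2.0 min, as a percentage of the L charged
2. concentration of X in solution at 2.0 min, in percent of saturation

In the spring run Z stood at every reading, and X counts Z too, so the difference between the columns reads the dissolved X. It averaged 9.50 % of the spring charge, which gave a saturated [X] of 7.12 mM, as a reading with its scatter. Over the flask's charge that made 14.2 %, which I called the holding share: the part of the L charged that stands dissolved as X at that saturated [X]. The spring run had X at 52 % of its own charge after 25.0 s, more than this share, so I expected crystals in the flask and a solution near saturation. My reckoning gave no figure for y.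

The forecast gave 82 % and 105 %, with the remark “Crystals protect X but redissolve as X is consumed”.

The flask gave 63.8 % and 99.7 %, so y lay 18 percentage points below the forecast.

    Q ⇌ J, rate k1*([Q] - [J]/K1) per volume of the first phase (partition coefficient = 0.550, kL = 0.0218 s⁻¹)
    L + Q → X (k = 5.54 M⁻¹ s⁻¹)
    Q + X → E (k = 3.15 M⁻¹ s⁻¹)
    Z ⇌ X, rate k4*(cs4 - [X]) while solid is left; crystals form when [X] > cs4 (solubility = 7.60 mM, k = 1.19 s⁻¹)
    X ⇌ G (K = 0.727, k = 0.00431 s⁻¹)
    Q → D (k = 0.00307 s⁻¹)

At 2.00 min the flask held X at 63.8 %, of which Z was 48.7 %, so 15.1 % stood dissolved, beside the holding share of 14.2 % read from the spring run. The neighbouring flask has the same equivalents and time but 0.013 M of L, so the same saturated [X] gives it a holding share of 54.8 %. At 2.00 min its X stood at 37.0 %, less than that share, and its Z stood at 0 %.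

The readings stem from a simulated flask with made-up constants; scatter was added.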